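| flask | starting material | second substrate | free enzyme | remark |
|---|---|---|---|---|
| cedar | 0.10 M | 3 equiv | 0.0039 mol% | run made earlier |
| larch | 0.10 M | 3 equiv | 0.0087 mol% | run made earlier |
| ash | 0.20 M | 3 equiv | 0.0058 mol% | run made earlier |
| flask | 0.10 M | 3.00 equiv | 0.0058 mol% |  |

| run | time / h | target / % | starting material / % |
|---|---|---|---|
| cedar | 5.00 | 10.2 | 89.2 |
| cedar | 15.0 | 27.6 | 71.6 |
| cedar | 25.0 | 41.3 | 59.3 |
| cedar | 40.0 | 56.9 | 43.1 |
| larch | 3.00 | 13.5 | 86.2 |
| larch | 8.00 | 33.7 | 66.4 |
| larch | 15.0 | 54.7 | 45.4 |
| larch | 40.0 | 91.6 | 8.6 |
| ash | 10.0 | 39.2 | 61.2 |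
| ash | 20.0 | 66.9 | 33.4 |
| ash | 30.0 | 84.4 | 15.3 |
| ash | 40.0 | 93.7 | 6.1 |

(scatter of a reading: 0.3 percentage points)

* apparent order in second substrate when 50% of the starting material are converted (percent change of the rate of making target for one percent more second substrate charged)



**Early rates.** At early times each run gives a turnover rate: target made per catalyst charged, per hour. Cedar gives 523 h⁻¹ and larch 517 h⁻¹, nearly the same, so at this charge the early rate follows the catalyst. Ash gives 676 h⁻¹ over its first 10.0 h.

**Tied orders.** An order is the percent change of the rate for one percent more of a concentration. Cedar, larch and ash share 3 equiv, so the two reagents rise together. Mean c(starting material) is 1.69 times higher in ash than in cedar, and the rate is 1.29 times higher. The two orders therefore sum to about 0.486.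

**One concentration.** Starting material is the limiting reagent, and I take it to use second substrate one for one. At 50% conversion the flask then holds c(second substrate) = 0.250 M. The amount used up to that point stays the same when more is charged. So one percent more charged raises this standing concentration by 1.20 percent. I call this ratio of charge to standing concentration the gearing.

**My reckoning.** Nothing here separates the two orders, so I give the second substrate an equal share. Multiplied by the gearing, that gives 0.292 for the flask.

**The forecast.** It says 0.1, within −0.1 to 0.3, and holds that the second substrate “barely matters”. My figure is higher.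

**The result.** The flask gives 0.64.

    starting material + free enzyme ⇌ first complex (K = 8.20 M⁻¹, k = 624 M⁻¹ s⁻¹)
    first complex ⇌ loaded enzyme + first product (K = 0.366 M, k = 0.640 s⁻¹)
    second substrate + loaded enzyme ⇌ second complex (K = 3.10 M⁻¹, k = 90.7 M⁻¹ s⁻¹)
    second complex → free enzyme + target (k = 0.724 s⁻¹)
    loaded enzyme → spent catalyst (k = 1.51 × 10⁻⁵ s⁻¹)

That is more than my figure and above the forecast's range. The flask reaches 50% conversion after 0.860 d, when 21.7% of its catalyst is spent catalyst. After 2.00 d the flask keeps 73% of its second substrate, so the gearing at that conversion is 1.37.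

The runs were computed from invented constants; noise was put on by code.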